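All constants were set for the occasion; the flask was simulated.

Divide the making of target by its loss before you run anything.

solid substrate 0.19 M; gas phase 39 mM (held); protic impurity 9.50 mM; time 80 min

    starting material + dissolved gas → target (k1 = 5.8 M⁻¹ min⁻¹)
    dissolved gas + target → over-reacted product (k2 = 3.4 M⁻¹ min⁻¹)
    solid substrate ⇌ starting material, rate k3*(cs3 - [starting material]) while solid is left; crystals form when [starting material] > cs3 (cs3 = 30 mM, k3 = 0.084 min⁻¹)
    dissolved gas + protic impurity → quenched reagent (k4 = 150 M⁻¹ min⁻¹)
    gas phase ⇌ dissolved gas, rate k5*(csat - [dissolved gas]) (k5 = 0.29 min⁻¹, csat = 39 mM)

- as a solid, counted per litre of solution: solid substrate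
- at the start none of the gas is dissolved
- at the start none of the solid substrate is in solution
- run time (flask): 80 min

- Sunday's: doubling the saturation concentration of gas phase, all else as stated
- Monday's: doubling the transfer coefficient of step 5, all else as stated
- Wednesday's: doubling the dissolution coefficient of step 3, all else as stated
- Tuesday's: doubling the solubility in step 3, all else as stated

- target at 80 min, in percent of the solid substrate charged
- the change that raises the amount of target at 80 min, in percent of the solid substrate charged most ("none" if none brings more than 2 percentage points) (Sunday's / Monday's / Wednesday's / Tuesday's / none)
- amount of target at 80 min, in percent of the solid substrate charged, after Monday's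

- Steps 1 and 2 both carry [dissolved gas], so their ratio loses it, and time with it. In this flask target stops growing when [target]/[starting material] reaches k1/k2 = 1.71, my standing ratio, a selectivity factor.
- I set the protic impurity aside: at its charge it gives dissolved gas a half-life of 0.49 min, far shorter than the run, so I expect its step to be over early.
- While solid is left, dissolving balances step 1, and gas transfer balances twice that, since steps 1 and 2 then run equally. Solving both gives [starting material] = 10.3 mM and [dissolved gas] = 27.6 mM.
- Target then loses half in 7.39 min, shorter than the run, so I reckon target at the standing ratio times [starting material], 9.27% of the charge. By this balance the solid lasts about 115 min.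
- By the same balances, I reckon Sunday's at 4.98%, less than my figure for the flask as charged.
- I reckon Monday's at 8.22%, also less.
- I reckon Wednesday's at 14.9%, and by this balance its solid lasts about 84.3 min, just past the asked time.
- The balances put Tuesday's at 23.2%, but by them its solid lasts about 66.1 min, shorter than the run, so they no longer hold at the asked time; I discount that figure and choose Wednesday's, which stands above my other figures.
- The forecast says 9.3%, Wednesday's and 8.2% after Monday's, holding that “more gas (Sunday's, Monday's) lowers the target by speeding over-reaction”.
- The flask gives 9.24%. Sunday's moves it by −4.3 percentage points, Monday's by −1 point to 8.22%, Wednesday's by 5.5 points, and Tuesday's by −0.82 points, so the best is Wednesday's.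
- This flask is not at rest at the asked time, though its target to starting material reads 1.70 against the standing ratio 1.71. Solid substrate stands at 28.3%, and my reckoning had it lasting 115 min. At 160 min target is down to 0.0734%. At 800 min target is 0% and over-reacted product 100%, so ten times the time changes the answer completely.
- With 0.47 M of solid, the balances contain no charge, so I expect the neighbour flask to hold the same [target] = 17.6 mM, which is 3.75% of its charge; the computed answer for that flask is 3.74%.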